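## The problem

The target is an ent-labdane, (2R,5R,9R,10R)-16-acetoxy-2-hydroxylabda-8(17),13Z-dien-15-oic acid: a trans-fused decalin (ring A C1–C5/C10, ring B C5–C10) with an exocyclic C8=C17 methylene and a C9 side chain ending in a Z-trisubstituted alkene that carries a free acid (C15) and an allylic acetate (C16). C5 lies between two quaternary carbons (C4 and C10), so the bonds to C5 are the hardest to form, and the C5–H/C10–CH3 relation must be trans. The stereocentres can be chained: C5 can direct an alkylation at C10, the axial C10 methyl then shields one face of C9, and the C2 substituent is equatorial, so it can be set under thermodynamic control in the rigid bicycle. Three groups will not survive rough treatment. The exocyclic alkene moves into the ring with strong acid. The acetate must be told apart from the free C2 hydroxyl. The Z-4-oxygenated enoic acid closes to a butenolide as soon as O16 is free next to an activated carboxyl. The enabling feature is that ring B with C17, together with C4 and its two methyls, contains exactly the ten carbons of (S)-carvone, whose isopropenyl group sits on C5 with the correct absolute configuration. The isopropenyl carbon can therefore become C4 through a tertiary radical that attacks C3 of an acrylate arm hung on C10, closing ring A without forming any bond to C5. The price is that the carvone carbonyl ends up at C9 and the carvone methyl is C17, so the side chain must be grown from a hindered ketone, the methylene must be made from a ring alkene, and C2 enters as carbon and must be exchanged for oxygen.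

## Retrosynthesis

Acid and acetate. Reconnecting O16 to C15 turns 30 into the 4-substituted butenolide 26 (through SEM ester 29, hydroxy ester 28 and carboxylate 27). This is preferred over an olefination across C13=C14, because the ring fixes C16 cis to C15 with no isomer possible. The precursor has neither free acid nor acetate. The forward sequence must open the lactone and cap both oxygens before it recloses, and then remove the SEM ester and the C2 silyl ether in one operation.

Exocyclic methylene. The C8=C17 alkene of 26 is traced to the ring alkene C7=C8 of 22 by way of the C17 alcohol 23 (cutting C7–H, restoring C17–O). A Wittig reaction on a C8 ketone is not available, since C17 is the carvone methyl and is already in place. The forward steps must oxidise C17 selectively and shift the alkene reductively without touching the butenolide.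

C12–C13. Cutting this bond gives the vinyl decalin 19 and commercial 4-bromofuran-2(5H)-one 20, to be joined by hydroboration and sp3–sp2 Suzuki–Miyaura coupling. A cut at C11–C12 would need a displacement at a hindered neopentyl-type carbon, and a cut at C13–C14 would reopen the geometry question.

C9 chain. The vinyl group of 19 comes from alcohol 17 (C11–C12 by Wittig reaction on aldehyde 18), 17 from diene 15 (C9–H and C11–O by hydroboration), and 15 from ketone 14 (C9=C11 by methylenation). This order lets the axial C10 methyl set C9 during hydroboration, which is more reliable than protonation of a C9 aldehyde enolate. The precursor 14 has only three stereocentres.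

C2 oxygen. The C2–O bond of 14 is traced through alcohol 13 and acetate 12 to methyl ketone 11, then to acid 9 and ester 8 (Baeyer–Villiger oxidation with retention). The exchange is placed at the enone stage because the conjugated, hindered C7=C8 alkene is the only alkene that tolerates a peracid.

Ring A (key). Cutting C3–C4 in 8 gives the carvone derivative 6, with an isopropenyl group on C5 and a 2-(methoxycarbonyl)allyl arm on C10. This removes a ring, a quaternary carbon and a stereocentre in one step, and avoids making the C4–C5 bond, which any cut closer to the ring fusion would require. The forward reaction must generate the tertiary radical at C4 selectively and close 6-endo.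

C10. Cutting the two C–C bonds at C10 of 6 leads to 6-methylcarvone 3, bromide 4 and finally (S)-carvone 1. The second alkylation must enter anti to the isopropenyl group.

## Roads not taken

Alternative 1: The cut passes through C5–C10 and C8–C9 and opens both rings to the acyclic triene A1. In the forward sense its (E)-3-methyl enoate (C9, C10) would add to the (E,E)-diene (C5–C8) across the C1–C4 tether to give octalin A2. The merit is real: two rings and C5, C9 and C10 arise together, C11 is already on C9 with the right relation to C20, and C17 is already oxygenated. In that respect this road is better than the chosen one, which spends steps 9 to 14 on the C9 chain and the methylene. The weak points lie in the cycloaddition. The dienophile is β,β-disubstituted, and the new C5–C10 bond joins a carbon that becomes quaternary to one next to the gem-dimethyl carbon. With a four-atom tether the preference between cis and trans fusion is small, and the only control element, the C2 silyl ether, is remote. A1 must also be made enantiopure with three defined alkenes, and A2 still needs hydrogenation of C6=C7 and extension of the ester. Against this, the chosen plan offers a ring fusion that cannot give isomers: C5 is bought and C10 is set by an established anti alkylation.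

Alternative 2: The cut is C9–C10 and C7–C8, with the C2 oxygen acylated by C11. The alkynoate ester A3 of a ring A dienol would cyclise on heating across its C10–C5–C6–C7 diene to the lactone-bridged diene A4. On paper this is the shortest road, and in two respects it is better than the chosen plan. The C2 oxygen is present from the start and also steers the dienophile to one face of C10, and the C17 allylsilane could give the exocyclic methylene and C9–H in one protodesilylation. The weak points are as follows. The ester tether must adopt its disfavoured cisoid rotamer. The diene terminus C10 is fully substituted, and the product is a bridged bicyclic lactone. C5 remains an alkene carbon between two quaternary centres, so its hydrogen must later be delivered trans to C20 with nothing in A4 to guarantee the face. C11 arrives as a carboxyl carbon and must be taken down to CH2. The dienol is required in the (S) series. The chosen plan is longer but never has to reduce a ring-fusion alkene.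

Alternative 3: The cut is C9–C10 and C5=C6. Under KOH in methanol the C10 enolate of the ring A ketone A5 would add to the alkylidene acetoacetate A6 at C9, and the acetyl methyl (C6) would then condense on the C5 carbonyl to give enone ester A7. The merits are convergence, an enolate that can form on one side only, and a product that already carries the C11–C12 arm and C17. The reversible conditions could settle C9 against C10, and a later dissolving-metal reduction of the enone should give the trans fusion, which is as dependable as taking C5 from the pool. The weak points are steric and stereochemical. The Michael step joins a tetrasubstituted enolate to a β-substituted acceptor and is easily reversed. The aldol closure must attack a carbonyl flanked by two quaternary carbons. The target needs A5 in the (4S) series, the mirror image of the enantiomer that is made on scale. Removal of the C7 oxygen and conversion of the C8 ester into a methylene remain. The chosen plan needs a comparable number of steps after ring formation, but its ring-forming bond (C3–C4) is unhindered and is made by a radical that tolerates the neighbouring quaternary centre.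

Key step: step 3

Assumption: the SMILES is read as the ent-labdane with 2R,5R,9R,10R configuration, the C2 hydroxyl equatorial and trans to the C10 methyl, and the CH2OAc group cis to the carboxyl (13Z).

## Route

Step 1
Reactants: 1 (S)-(+)-carvone
Product: 3 6-methylcarvone (C6 epimer mixture), via lithium dienolate 2 (not isolated)
Conditions: LiN(i-Pr)2, THF, −78 °C; MeI, −78 → 0 °C
Reagents that add atoms: iodomethane, CI
Why: Kinetic deprotonation of the enone at the α' methylene gives the cross-conjugated lithium dienolate, which is C-methylated (enolate alkylation); the new centre is an epimer mixture that is erased in step 2.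

Step 2
Reactants: 3 6-methylcarvone; 4 methyl 2-(bromomethyl)prop-2-enoate
Product: 6 carvone-derived acrylate (methyl and acrylate arm on C10; arm trans to isopropenyl), via lithium enolate 5 (not isolated)
Conditions: LiN(i-Pr)2, THF, −78 °C; then 4, DMPU, −78 → −20 °C
Reagents that add atoms: none
Why: The tetrasubstituted enolate is alkylated by the allylic bromide (direct or addition–elimination, same product) on the face opposite the neighbouring isopropenyl group, as in established double alkylations of carvone. This sets the C10 quaternary centre with the methyl cis and the arm trans to isopropenyl.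

Step 3
Reactants: 6 carvone-derived acrylate
Product: 8 trans-decalin enone with equatorial C2 methyl ester, via axial C2 ester 7 (not isolated)
Conditions: Fe(acac)3 (30 mol%), PhSiH3, EtOH/(CH2OH)2, 60 °C; then NaOMe, MeOH, 23 °C
Reagents that add atoms: none
Why: An iron hydride formed from Fe(acac)3 and PhSiH3 transfers a hydrogen atom to the CH2 terminus of the electron-rich 1,1-disubstituted isopropenyl alkene, giving the tertiary C4 radical. This nucleophilic radical adds to the unsubstituted terminus (C3) of the tethered acrylate in a 6-endo-trig closure that forms C3–C4 and ring A; the closest known reaction type is the iron-hydride-initiated reductive olefin coupling in its intramolecular Giese form, which is established for quaternary carbons. 6-endo is preferred over 5-exo because attack at the inner carbon would meet a fully substituted centre and give a primary radical, whereas attack at CH2 is polarity-matched and gives the ester-stabilised radical. That radical is reduced by divalent iron to the enolate and protonated by ethanol. The ring fusion is not at stake, since C5 comes from carvone and C10 from step 2, and their trans arms close ring A as a chair. The only new stereocentre is C2: kinetic protonation from the open face may give the axial ester 7, and NaOMe equilibrates it through the ester enolate to 8, which avoids 1,3-diaxial contact with the axial C4 and C10 methyls. The step needs hydrogen-atom transfer to the isopropenyl group in preference to the acrylate and the enone; the unconjugated, electron-rich alkene is the best hydrogen-atom acceptor, and the conjugated alkenes act only as radical acceptors.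

Step 4
Reactants: 8 equatorial C2 methyl ester
Product: 9 C2 carboxylic acid
Conditions: LiOH, THF/MeOH/H2O, 23 °C; then aq. HCl
Reagents that add atoms: lithium hydroxide, [Li+].[OH-]
Why: Saponification of an unhindered equatorial ester; the enone is inert to aqueous LiOH at 23 °C and the equatorial configuration is the thermodynamic one.

Step 5
Reactants: 9 C2 carboxylic acid
Product: 11 C2 methyl ketone, via acid chloride 10 (not isolated)
Conditions: (COCl)2, DMF (cat.), CH2Cl2, 0 → 23 °C; concentrate; MeZnCl, Pd(PPh3)4 (5 mol%), THF, 0 → 23 °C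
Reagents that add atoms: methylzinc chloride, C[Zn]Cl
Why: Negishi acylation: oxidative addition of the acid chloride to zerovalent palladium, transmetallation from MeZnCl and reductive elimination give the ketone. Organozinc reagents do not add to the hindered enone, which a lithium or magnesium reagent would attack.

Step 6
Reactants: 11 C2 methyl ketone
Product: 12 C2 acetate
Conditions: mCPBA, CH2Cl2, 23 → 40 °C
Reagents that add atoms: 3-chloroperbenzoic acid, OOC(=O)c1cccc(Cl)c1
Why: Baeyer–Villiger oxidation: the secondary C2 carbon migrates in preference to methyl with retention, so the equatorial C–C bond becomes the equatorial C–O bond. The only alkene present is the electron-poor, hindered enone, which should resist the peracid.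

Step 7
Reactants: 12 C2 acetate
Product: 13 C2 alcohol
Conditions: K2CO3, MeOH, 23 °C
Reagents that add atoms: none
Why: Base-catalysed methanolysis of the acetate; no stereocentre is touched.

Step 8
Reactants: 13 C2 alcohol
Product: 14 C2 TBS ether
Conditions: TBSCl, imidazole, DMF, 23 °C
Reagents that add atoms: tert-butyldimethylsilyl chloride, CC(C)(C)[Si](C)(C)Cl
Why: Silylation of the equatorial secondary alcohol; the ether must withstand ylides, boranes, oxidants, palladium and hydroxide up to step 15 and leave with fluoride in step 16.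

Step 9
Reactants: 14 C2 TBS ether (C9 enone)
Product: 15 C9 methylidene diene
Conditions: Ph3PCH3Br, KOt-Bu, toluene, 90 °C
Reagents that add atoms: methyltriphenylphosphonium bromide, C[P+](c1ccccc1)(c1ccccc1)c1ccccc1.[Br-]
Why: Wittig methylenation under the forcing alkoxide conditions used for hindered ketones installs C11; C10 bears no hydrogen, so nothing can epimerise.

Step 10
Reactants: 15 C9 methylidene diene
Product: 17 C11 alcohol with 9R configuration, via B-alkyl-9-BBN 16 (not isolated)
Conditions: 9-BBN, THF, 0 → 40 °C; then NaOH, H2O2, H2O, 0 °C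
Reagents that add atoms: hydrogen peroxide, OO
Why: Hydroboration–oxidation: boron adds to the terminal C11 of the exocyclic alkene and hydrogen to C9 from the face opposite the axial C10 methyl, so C11 ends equatorial and cis to C20 (9R). The trisubstituted C7=C8 alkene reacts far more slowly with 9-BBN.

Step 11
Reactants: 17 C11 alcohol
Product: 19 C9 vinyl decalin, via C11 aldehyde 18 (not isolated)
Conditions: Dess–Martin periodinane, pyridine, CH2Cl2, 0 °C; filter, concentrate; Ph3PCH3Br, KN(SiMe3)2, THF, −78 → 0 °C
Reagents that add atoms: methyltriphenylphosphonium bromide, C[P+](c1ccccc1)(c1ccccc1)c1ccccc1.[Br-]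
Why: Buffered Dess–Martin oxidation followed at once by Wittig methylenation adds C12. The β,γ-unsaturated aldehyde is not stored, so C9 should neither epimerise nor let the ring alkene move into conjugation.

Step 12
Reactants: 19 C9 vinyl decalin; 20 4-bromofuran-2(5H)-one
Product: 22 Δ7 butenolide, via B-alkyl-9-BBN 21 (not isolated)
Conditions: 9-BBN, THF, 0 → 23 °C; then 20, PdCl2(dppf), AsPh3, Cs2CO3, DMF/THF/H2O, 23 °C
Reagents that add atoms: none
Why: 9-BBN hydroborates the monosubstituted vinyl group at C12 in preference to the trisubstituted ring alkene, and B-alkyl Suzuki–Miyaura coupling with the vinylogous acyl bromide forms C12–C13. The lactone ring fixes C16 cis to C15.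

Step 13
Reactants: 22 Δ7 butenolide
Product: 23 C17 allylic alcohol
Conditions: SeO2 (0.3 equiv), t-BuOOH, CH2Cl2, 0 → 23 °C
Reagents that add atoms: selenium dioxide, O=[Se]=O; tert-butyl hydroperoxide, CC(C)(C)OO
Why: SeO2 allylic oxidation (ene reaction, then [2,3]-sigmatropic shift) occurs at the disubstituted end of the electron-rich trisubstituted alkene, where the methyl C17 is preferred over the hindered methine C9. The electron-poor butenolide alkene is not an ene partner.

Step 14
Reactants: 23 C17 allylic alcohol
Product: 26 Δ8(17) butenolide, via sulfonylhydrazine adduct 24 (not isolated), via allylic diazene 25 (not isolated)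
Conditions: 2-nitrobenzenesulfonylhydrazide, PPh3, DEAD, THF, −30 °C; then 23 °C
Reagents that add atoms: none
Why: Mitsunobu displacement of the primary allylic alcohol, loss of the sulfinic acid on warming, and retro-ene loss of N2 from the monoalkyl diazene deliver hydrogen to C7 and move the alkene to C8=C17 (reductive 1,3-transposition of an allylic alcohol). C7 becomes CH2, so no stereocentre is involved.

Step 15
Reactants: 26 Δ8(17) butenolide
Product: 29 Z-acetoxy SEM ester, via potassium hydroxy carboxylate 27 (not isolated), via hydroxy SEM ester 28 (not isolated)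
Conditions: KOH (1.05 equiv), THF/H2O, 0 °C; evaporate, toluene azeotrope; SEMCl, DMF, 0 °C; then Ac2O, pyridine, DMAP (cat.), 0 °C
Reagents that add atoms: potassium hydroxide, [K+].[OH-]; 2-(trimethylsilyl)ethoxymethyl chloride, C[Si](C)(C)CCOCCl; acetic anhydride, CC(=O)OC(C)=O
Why: Hydroxide opens the lactone by acyl–oxygen cleavage to the Z-hydroxy carboxylate, whose geometry comes from the ring. O-Alkylation of the carboxylate and acetylation of the primary alcohol in the same flask cap both ends before the lactone can reform.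

Step 16
Reactants: 29 Z-acetoxy SEM ester
Product: 30 target acid
Conditions: HF (48% aq.), MeCN, 0 → 23 °C
Reagents that add atoms: none
Why: Cleavage of the secondary TBS ether and fluoride-triggered fragmentation of the SEM ester free the C2 hydroxyl and the acid in one operation. The allylic acetate and the exocyclic alkene should tolerate dilute HF at this temperature.

## Compound list

1 | (S)-(+)-carvone, (5S)-2-methyl-5-(prop-1-en-2-yl)cyclohex-2-en-1-one | CC1=CC[C@@H](CC1=O)C(C)=C | starting material
2 | lithium (3S)-6-methyl-3-(prop-1-en-2-yl)cyclohexa-1,5-dien-1-olate | CC1=CC[C@H](C(C)=C)C=C1O[Li] | intermediate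
3 | (5S)-2,6-dimethyl-5-(prop-1-en-2-yl)cyclohex-2-en-1-one, C6 epimer mixture | CC1=CC[C@H](C(C)=C)C(C)C1=O | intermediate
4 | methyl 2-(bromomethyl)prop-2-enoate | C=C(CBr)C(=O)OC | starting material
5 | lithium (3R)-2,6-dimethyl-3-(prop-1-en-2-yl)cyclohexa-1,5-dien-1-olate | CC1=CC[C@H](C(C)=C)C(C)=C1O[Li] | intermediate
6 | methyl 2-{[(1R,6R)-1,3-dimethyl-2-oxo-6-(prop-1-en-2-yl)cyclohex-3-en-1-yl]methyl}prop-2-enoate | CC1=CC[C@H](C(C)=C)[C@@](C)(CC(=C)C(=O)OC)C1=O | intermediate
7 | methyl (2S,4aR,8aR)-4,4,7,8a-tetramethyl-8-oxo-1,2,3,4,4a,5,8,8a-octahydronaphthalene-2-carboxylate (axial ester) | CC1=CC[C@@H]2C(C)(C)C[C@H](C(=O)OC)C[C@@]2(C)C1=O | intermediate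
8 | methyl (2R,4aR,8aR)-4,4,7,8a-tetramethyl-8-oxo-1,2,3,4,4a,5,8,8a-octahydronaphthalene-2-carboxylate (equatorial ester) | CC1=CC[C@@H]2C(C)(C)C[C@@H](C(=O)OC)C[C@@]2(C)C1=O | intermediate
9 | (2R,4aR,8aR)-4,4,7,8a-tetramethyl-8-oxo-1,2,3,4,4a,5,8,8a-octahydronaphthalene-2-carboxylic acid | CC1=CC[C@@H]2C(C)(C)C[C@@H](C(=O)O)C[C@@]2(C)C1=O | intermediate
10 | (2R,4aR,8aR)-4,4,7,8a-tetramethyl-8-oxo-1,2,3,4,4a,5,8,8a-octahydronaphthalene-2-carbonyl chloride | CC1=CC[C@@H]2C(C)(C)C[C@@H](C(=O)Cl)C[C@@]2(C)C1=O | intermediate
11 | (4aR,7R,8aR)-7-acetyl-2,5,5,8a-tetramethyl-4a,5,6,7,8,8a-hexahydronaphthalen-1(4H)-one | CC1=CC[C@@H]2C(C)(C)C[C@@H](C(C)=O)C[C@@]2(C)C1=O | intermediate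
12 | (2R,4aR,8aR)-4,4,7,8a-tetramethyl-8-oxo-1,2,3,4,4a,5,8,8a-octahydronaphthalen-2-yl acetate | CC1=CC[C@@H]2C(C)(C)C[C@@H](OC(C)=O)C[C@@]2(C)C1=O | intermediate
13 | (4aR,7R,8aR)-7-hydroxy-2,5,5,8a-tetramethyl-4a,5,6,7,8,8a-hexahydronaphthalen-1(4H)-one | CC1=CC[C@@H]2C(C)(C)C[C@@H](O)C[C@@]2(C)C1=O | intermediate
14 | (4aR,7R,8aR)-7-[(tert-butyldimethylsilyl)oxy]-2,5,5,8a-tetramethyl-4a,5,6,7,8,8a-hexahydronaphthalen-1(4H)-one | CC1=CC[C@@H]2C(C)(C)C[C@@H](O[Si](C)(C)C(C)(C)C)C[C@@]2(C)C1=O | intermediate
15 | tert-butyldimethyl{[(2R,4aR,8aR)-4,4,7,8a-tetramethyl-8-methylidene-1,2,3,4,4a,5,8,8a-octahydronaphthalen-2-yl]oxy}silane | CC1=CC[C@@H]2C(C)(C)C[C@@H](O[Si](C)(C)C(C)(C)C)C[C@@]2(C)C1=C | intermediate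
16 | 9-{[(1R,4aR,7R,8aS)-7-[(tert-butyldimethylsilyl)oxy]-2,5,5,8a-tetramethyl-1,4,4a,5,6,7,8,8a-octahydronaphthalen-1-yl]methyl}-9-borabicyclo[3.3.1]nonane | CC1=CC[C@@H]2C(C)(C)C[C@@H](O[Si](C)(C)C(C)(C)C)C[C@@]2(C)[C@@H]1CB1C2CCCC1CCC2 | intermediate
17 | [(1R,4aR,7R,8aR)-7-[(tert-butyldimethylsilyl)oxy]-2,5,5,8a-tetramethyl-1,4,4a,5,6,7,8,8a-octahydronaphthalen-1-yl]methanol | CC1=CC[C@@H]2C(C)(C)C[C@@H](O[Si](C)(C)C(C)(C)C)C[C@@]2(C)[C@@H]1CO | intermediate
18 | (1R,4aR,7R,8aR)-7-[(tert-butyldimethylsilyl)oxy]-2,5,5,8a-tetramethyl-1,4,4a,5,6,7,8,8a-octahydronaphthalene-1-carbaldehyde | CC1=CC[C@@H]2C(C)(C)C[C@@H](O[Si](C)(C)C(C)(C)C)C[C@@]2(C)[C@@H]1C=O | intermediate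
19 | tert-butyl{[(2R,4aR,8R,8aR)-8-ethenyl-4,4,7,8a-tetramethyl-1,2,3,4,4a,5,8,8a-octahydronaphthalen-2-yl]oxy}dimethylsilane | CC1=CC[C@@H]2C(C)(C)C[C@@H](O[Si](C)(C)C(C)(C)C)C[C@@]2(C)[C@@H]1C=C | intermediate
20 | 4-bromofuran-2(5H)-one | O=C1C=C(Br)CO1 | starting material
21 | 9-{2-[(1R,4aR,7R,8aR)-7-[(tert-butyldimethylsilyl)oxy]-2,5,5,8a-tetramethyl-1,4,4a,5,6,7,8,8a-octahydronaphthalen-1-yl]ethyl}-9-borabicyclo[3.3.1]nonane | CC1=CC[C@@H]2C(C)(C)C[C@@H](O[Si](C)(C)C(C)(C)C)C[C@@]2(C)[C@@H]1CCB1C2CCCC1CCC2 | intermediate
22 | 4-{2-[(1R,4aR,7R,8aR)-7-[(tert-butyldimethylsilyl)oxy]-2,5,5,8a-tetramethyl-1,4,4a,5,6,7,8,8a-octahydronaphthalen-1-yl]ethyl}furan-2(5H)-one | CC1=CC[C@@H]2C(C)(C)C[C@@H](O[Si](C)(C)C(C)(C)C)C[C@@]2(C)[C@@H]1CCC1=CC(=O)OC1 | intermediate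
23 | 4-{2-[(1S,4aR,7R,8aR)-7-[(tert-butyldimethylsilyl)oxy]-2-(hydroxymethyl)-5,5,8a-trimethyl-1,4,4a,5,6,7,8,8a-octahydronaphthalen-1-yl]ethyl}furan-2(5H)-one | OCC1=CC[C@@H]2C(C)(C)C[C@@H](O[Si](C)(C)C(C)(C)C)C[C@@]2(C)[C@@H]1CCC1=CC(=O)OC1 | intermediate
24 | N-{[(1S,4aR,7R,8aR)-7-[(tert-butyldimethylsilyl)oxy]-5,5,8a-trimethyl-1-[2-(5-oxo-2,5-dihydrofuran-3-yl)ethyl]-1,4,4a,5,6,7,8,8a-octahydronaphthalen-2-yl]methyl}-2-nitrobenzenesulfonohydrazide | NN(CC1=CC[C@@H]2C(C)(C)C[C@@H](O[Si](C)(C)C(C)(C)C)C[C@@]2(C)[C@@H]1CCC1=CC(=O)OC1)S(=O)(=O)c1ccccc1[N+](=O)[O-] | intermediate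
25 | 4-{2-[(1S,4aR,7R,8aR)-7-[(tert-butyldimethylsilyl)oxy]-2-(diazenylmethyl)-5,5,8a-trimethyl-1,4,4a,5,6,7,8,8a-octahydronaphthalen-1-yl]ethyl}furan-2(5H)-one | N=NCC1=CC[C@@H]2C(C)(C)C[C@@H](O[Si](C)(C)C(C)(C)C)C[C@@]2(C)[C@@H]1CCC1=CC(=O)OC1 | intermediate
26 | 4-{2-[(1R,4aR,7R,8aR)-7-[(tert-butyldimethylsilyl)oxy]-5,5,8a-trimethyl-2-methylidenedecahydronaphthalen-1-yl]ethyl}furan-2(5H)-one | C=C1CC[C@@H]2C(C)(C)C[C@@H](O[Si](C)(C)C(C)(C)C)C[C@@]2(C)[C@@H]1CCC1=CC(=O)OC1 | intermediate
27 | potassium (2Z)-5-[(1R,4aR,7R,8aR)-7-[(tert-butyldimethylsilyl)oxy]-5,5,8a-trimethyl-2-methylidenedecahydronaphthalen-1-yl]-3-(hydroxymethyl)pent-2-enoate | C=C1CC[C@@H]2C(C)(C)C[C@@H](O[Si](C)(C)C(C)(C)C)C[C@@]2(C)[C@@H]1CC/C(=C/C(=O)[O-])CO.[K+] | intermediate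
28 | [2-(trimethylsilyl)ethoxy]methyl (2Z)-5-[(1R,4aR,7R,8aR)-7-[(tert-butyldimethylsilyl)oxy]-5,5,8a-trimethyl-2-methylidenedecahydronaphthalen-1-yl]-3-(hydroxymethyl)pent-2-enoate | C=C1CC[C@@H]2C(C)(C)C[C@@H](O[Si](C)(C)C(C)(C)C)C[C@@]2(C)[C@@H]1CC/C(=C/C(=O)OCOCC[Si](C)(C)C)CO | intermediate
29 | [2-(trimethylsilyl)ethoxy]methyl (2Z)-3-[(acetyloxy)methyl]-5-[(1R,4aR,7R,8aR)-7-[(tert-butyldimethylsilyl)oxy]-5,5,8a-trimethyl-2-methylidenedecahydronaphthalen-1-yl]pent-2-enoate | C=C1CC[C@@H]2C(C)(C)C[C@@H](O[Si](C)(C)C(C)(C)C)C[C@@]2(C)[C@@H]1CC/C(=C/C(=O)OCOCC[Si](C)(C)C)COC(C)=O | intermediate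
30 | (2Z)-3-[(acetyloxy)methyl]-5-[(1R,4aR,7R,8aR)-7-hydroxy-5,5,8a-trimethyl-2-methylidenedecahydronaphthalen-1-yl]pent-2-enoic acid | C=C1CC[C@@H]2C(C)(C)C[C@@H](O)C[C@@]2(C)[C@@H]1CC/C(=C/C(=O)O)COC(C)=O | target

## Step count and risks

Total: 16 steps. Longest linear sequence: 16 steps from 1 (4 and 20 are purchased).

Step 3 (key step). The likely failure is misdirected or unproductive hydrogen-atom transfer: transfer to the acrylate, or a second hydrogen quenching the tertiary radical before it cyclises, which would simply saturate the isopropenyl group. The fallback makes the same radical from a halide and sets out from 6. Ionic Markovnikov addition of HBr in acetic acid at 0 °C to the isopropenyl group, as known for carvone itself, should give methyl 2-{[(1R,6S)-6-(2-bromopropan-2-yl)-1,3-dimethyl-2-oxocyclohex-3-en-1-yl]methyl}prop-2-enoate F1. Slow addition of Bu3SnH with AIBN in benzene at 80 °C abstracts bromine, the C4 radical closes 6-endo onto the acrylate and is quenched by the stannane, and NaOMe in methanol equilibrates the resulting mixture of 7 and 8, returning to the route at 8.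

Step 6. The migration of a cyclohexyl carbon from a methyl ketone is slow, and during a long exposure the peracid may begin to oxidise the enone (epoxidation or ring expansion). The fallback replaces the oxidation by a radical decarboxylation, sets out from 9 and returns at 13. Coupling of 9 with N-hydroxypyridine-2-thione (DCC) gives the thiohydroxamate ester 2-thioxopyridin-1(2H)-yl (2R,4aR,8aR)-4,4,7,8a-tetramethyl-8-oxo-1,2,3,4,4a,5,8,8a-octahydronaphthalene-2-carboxylate F2. Visible-light photolysis under O2 with t-BuSH gives the C2 hydroperoxide (4aR,7R,8aR)-7-hydroperoxy-2,5,5,8a-tetramethyl-4a,5,6,7,8,8a-hexahydronaphthalen-1(4H)-one F3, which PPh3 reduces to 13. Here C2 is set kinetically: oxygen is captured on the equatorial face, because the axial face is closed by the C4 and C10 methyls.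

Step 9. The carbonyl is neopentyl and conjugated, so the ylide may act as a base (vinylogous deprotonation at C6) or fail to add. The fallback replaces olefination by addition and elimination, sets out from 14 and returns at 15. MeLi with CeCl3 in THF at −78 °C adds 1,2 to give (1R,4aR,7R,8aR)-7-[(tert-butyldimethylsilyl)oxy]-1,2,5,5,8a-pentamethyl-1,4,4a,5,6,7,8,8a-octahydronaphthalen-1-ol F4. The Burgess reagent in toluene at 60 °C then eliminates syn toward the only carbon bearing β-hydrogens, the new methyl, giving 15.

Step 11. The C9 hydrogen of aldehyde 18 is both allylic and α to the carbonyl, so epimerisation or migration of the ring alkene into conjugation may outrun the Wittig reaction. The fallback reverses the polarity so that C9 is never α to a carbonyl; it sets out from 17 and returns at 19. Mitsunobu thioetherification with 1-phenyl-1H-tetrazole-5-thiol gives 5-({[(1R,4aR,7R,8aR)-7-[(tert-butyldimethylsilyl)oxy]-2,5,5,8a-tetramethyl-1,4,4a,5,6,7,8,8a-octahydronaphthalen-1-yl]methyl}sulfanyl)-1-phenyl-1H-tetrazole F5. Oxidation with (NH4)6Mo7O24 and H2O2 in ethanol, which spares the ring alkene, gives the corresponding sulfone F6. Julia–Kocienski olefination (KN(SiMe3)2, THF, −78 °C, then monomeric formaldehyde) gives 19.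

Step 13. Allylic oxidation may be misdirected to C6 or to the C9 methine, or may run on to the C17 enal. The fallback moves the alkene through an epoxide, sets out from 22 and returns at 26, bypassing 23 to 25. mCPBA epoxidises only the electron-rich ring alkene, from the face opposite the C10 methyl, to give 4-{2-[7-[(tert-butyldimethylsilyl)oxy]-7,8-epoxy decalinyl]ethyl}furan-2(5H)-one F7 (labdane numbering, epoxide on the face of H5 and H9). Cp2TiCl, made from Cp2TiCl2 and Mn (trivalent titanium), opens it homolytically at the tertiary C8–O bond, and loss of a C17 hydrogen gives the exocyclic allylic alcohol, the 7-hydroxy-8(17)-ene F8. Methyl chloroformate and pyridine give its methyl carbonate F9. Pd(OAc)2, n-Bu3P and HCO2NH4 in THF then deliver hydride to the more substituted allyl terminus C7, leaving the C8=C17 alkene of 26.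

Step 15. The hydroxy ester 28 may relactonise to 26 faster than it is acetylated, all the more because the SEM ester is an activated ester. The fallback never exposes a free hydroxyl beside an unhindered ester; it sets out from 27 (made from 26 as in step 15) and returns at 30. Et3SiCl and imidazole silylate both oxygens to give the triethylsilyl ester triethylsilyl ether F10. K2CO3 in aqueous methanol hydrolyses only the silyl ester, giving the (2Z)-3-{[(triethylsilyl)oxy]methyl} acid F11, which cannot lactonise. Boc2O, DMAP and t-BuOH give its tert-butyl ester F12. HF·pyridine removes both silyl ethers to give the diol tert-butyl ester F13, in which the bulky ester resists ring closure. AcCl and 2,4,6-collidine at −78 °C acetylate the primary allylic hydroxyl selectively to give the acetoxy tert-butyl ester F14. TMSOTf with 2,6-lutidine, then water, cleaves the tert-butyl ester to 30.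

## Further compounds

F1 | step 3 | methyl 2-{[(1R,6S)-6-(2-bromopropan-2-yl)-1,3-dimethyl-2-oxocyclohex-3-en-1-yl]methyl}prop-2-enoate | CC1=CC[C@H](C(C)(C)Br)[C@@](C)(CC(=C)C(=O)OC)C1=O
F2 | step 6 | 2-thioxopyridin-1(2H)-yl (2R,4aR,8aR)-4,4,7,8a-tetramethyl-8-oxo-1,2,3,4,4a,5,8,8a-octahydronaphthalene-2-carboxylate | CC1=CC[C@@H]2C(C)(C)C[C@@H](C(=O)ON3C=CC=CC3=S)C[C@@]2(C)C1=O
F3 | step 6 | (4aR,7R,8aR)-7-hydroperoxy-2,5,5,8a-tetramethyl-4a,5,6,7,8,8a-hexahydronaphthalen-1(4H)-one | CC1=CC[C@@H]2C(C)(C)C[C@@H](OO)C[C@@]2(C)C1=O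
F4 | step 9 | (1R,4aR,7R,8aR)-7-[(tert-butyldimethylsilyl)oxy]-1,2,5,5,8a-pentamethyl-1,4,4a,5,6,7,8,8a-octahydronaphthalen-1-ol | CC1=CC[C@@H]2C(C)(C)C[C@@H](O[Si](C)(C)C(C)(C)C)C[C@@]2(C)[C@]1(C)O
F5 | step 11 | 5-({[(1R,4aR,7R,8aR)-7-[(tert-butyldimethylsilyl)oxy]-2,5,5,8a-tetramethyl-1,4,4a,5,6,7,8,8a-octahydronaphthalen-1-yl]methyl}sulfanyl)-1-phenyl-1H-tetrazole | CC1=CC[C@@H]2C(C)(C)C[C@@H](O[Si](C)(C)C(C)(C)C)C[C@@]2(C)[C@@H]1CSc1nnnn1-c1ccccc1
F6 | step 11 | 5-({[(1R,4aR,7R,8aR)-7-[(tert-butyldimethylsilyl)oxy]-2,5,5,8a-tetramethyl-1,4,4a,5,6,7,8,8a-octahydronaphthalen-1-yl]methyl}sulfonyl)-1-phenyl-1H-tetrazole | CC1=CC[C@@H]2C(C)(C)C[C@@H](O[Si](C)(C)C(C)(C)C)C[C@@]2(C)[C@@H]1CS(=O)(=O)c1nnnn1-c1ccccc1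
F7 | step 13 | 7,8-epoxide of 22 (labdane numbering; oxygen on the face of H5 and H9) | C[C@]12O[C@H]1C[C@@H]3C(C)(C)C[C@@H](O[Si](C)(C)C(C)(C)C)C[C@@]3(C)[C@@H]2CCC4=CC(=O)OC4
F8 | step 13 | 4-{2-[7-[(tert-butyldimethylsilyl)oxy]-3-hydroxy-5,5,8a-trimethyl-2-methylidenedecahydronaphthalen-1-yl]ethyl}furan-2(5H)-one (labdane 7-hydroxy-8(17)-ene) | C=C1[C@@H](O)C[C@@H]2C(C)(C)C[C@@H](O[Si](C)(C)C(C)(C)C)C[C@@]2(C)[C@@H]1CCC1=CC(=O)OC1
F9 | step 13 | methyl carbonate of F8 | C=C1[C@@H](OC(=O)OC)C[C@@H]2C(C)(C)C[C@@H](O[Si](C)(C)C(C)(C)C)C[C@@]2(C)[C@@H]1CCC1=CC(=O)OC1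
F10 | step 15 | triethylsilyl (2Z)-5-[(1R,4aR,7R,8aR)-7-[(tert-butyldimethylsilyl)oxy]-5,5,8a-trimethyl-2-methylidenedecahydronaphthalen-1-yl]-3-{[(triethylsilyl)oxy]methyl}pent-2-enoate | C=C1CC[C@@H]2C(C)(C)C[C@@H](O[Si](C)(C)C(C)(C)C)C[C@@]2(C)[C@@H]1CC/C(=C/C(=O)O[Si](CC)(CC)CC)CO[Si](CC)(CC)CC
F11 | step 15 | (2Z)-5-[(1R,4aR,7R,8aR)-7-[(tert-butyldimethylsilyl)oxy]-5,5,8a-trimethyl-2-methylidenedecahydronaphthalen-1-yl]-3-{[(triethylsilyl)oxy]methyl}pent-2-enoic acid | C=C1CC[C@@H]2C(C)(C)C[C@@H](O[Si](C)(C)C(C)(C)C)C[C@@]2(C)[C@@H]1CC/C(=C/C(=O)O)CO[Si](CC)(CC)CC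
F12 | step 15 | tert-butyl ester of F11 | C=C1CC[C@@H]2C(C)(C)C[C@@H](O[Si](C)(C)C(C)(C)C)C[C@@]2(C)[C@@H]1CC/C(=C/C(=O)OC(C)(C)C)CO[Si](CC)(CC)CC
F13 | step 15 | tert-butyl (2Z)-5-[(1R,4aR,7R,8aR)-7-hydroxy-5,5,8a-trimethyl-2-methylidenedecahydronaphthalen-1-yl]-3-(hydroxymethyl)pent-2-enoate | C=C1CC[C@@H]2C(C)(C)C[C@@H](O)C[C@@]2(C)[C@@H]1CC/C(=C/C(=O)OC(C)(C)C)CO
F14 | step 15 | tert-butyl (2Z)-3-[(acetyloxy)methyl]-5-[(1R,4aR,7R,8aR)-7-hydroxy-5,5,8a-trimethyl-2-methylidenedecahydronaphthalen-1-yl]pent-2-enoate | C=C1CC[C@@H]2C(C)(C)C[C@@H](O)C[C@@]2(C)[C@@H]1CC/C(=C/C(=O)OC(C)(C)C)COC(C)=O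
A1 | alternative 1 | methyl (2E,5S,8E,10E)-12-[(tert-butyldimethylsilyl)oxy]-3,7,7-trimethyl-5-[(triisopropylsilyl)oxy]dodeca-2,8,10-trienoate | COC(=O)/C=C(\C)C[C@H](O[Si](C(C)C)(C(C)C)C(C)C)CC(C)(C)/C=C/C=C/CO[Si](C)(C)C(C)(C)C
A2 | alternative 1 | trans-fused methyl 2-{[(tert-butyldimethylsilyl)oxy]methyl}-5,5,8a-trimethyl-7-[(triisopropylsilyl)oxy]-1,2,4a,5,6,7,8,8a-octahydronaphthalene-1-carboxylate | CC(C)(C)[Si](C)(C)OC[C@@H]1C=C[C@@H]2C(C)(C)C[C@@H](O[Si](C(C)C)(C(C)C)C(C)C)C[C@@]2(C)[C@@H]1C(=O)OC
A3 | alternative 2 | (1S)-4-ethenyl-3,5,5-trimethylcyclohex-3-en-1-yl 4-(trimethylsilyl)but-2-ynoate | C[Si](C)(C)CC#CC(=O)O[C@@H]1CC(C)(C)C(C=C)=C(C)C1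
A4 | alternative 2 | C2–O–C11 lactone-bridged ring A and ring B 5,8-diene with C17 trimethylsilyl group | C[Si](C)(C)CC1=C2C(=O)O[C@@H]3CC(C)(C)C(=CC1)[C@@]2(C)C3
A5 | alternative 3 | (4S,6S)-2,2,6-trimethyl-4-[(triisopropylsilyl)oxy]cyclohexan-1-one | C[C@H]1C[C@@H](CC(C)(C)C1=O)O[Si](C(C)C)(C(C)C)C(C)C
A6 | alternative 3 | methyl 2-acetyl-5-[(tert-butyldimethylsilyl)oxy]pent-2-enoate (alkene isomer mixture) | CC(=O)C(=CCCO[Si](C)(C)C(C)(C)C)C(=O)OC
A7 | alternative 3 | bicyclic enone with C7 ketone, C8 methyl ester, C9 2-(tert-butyldimethylsilyloxy)ethyl arm and C2 triisopropylsilyl ether | COC(=O)[C@H]1C(=O)C=C2C(C)(C)C[C@@H](O[Si](C(C)C)(C(C)C)C(C)C)C[C@@]2(C)[C@@H]1CCO[Si](C)(C)C(C)(C)C
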